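The hindered C6–C8'' axis is never made by coupling. Instead, ring A of the 6-linked flavone (unit 1) is built around it. In that ring C6 lies between oxygenated C5 and C7, and C4a/C8a belong to a 4-pyranone. A [4+2] union produces exactly this pattern. The diene is a fused 2-pyranone (carbons C4a=C8a–C8=C7, oxygen already on C7). The dienophile is an aryl ketene acetal that delivers C5 and C6. One heating forms C4a–C5 and C6–C7, expels CO2 and methanol, and gives the whole protected biflavone. The precursors are a 7-benzyloxy-2-anisylpyrano[4,3-b]pyran-4,5-dione and an 8-(2,2-dimethoxyvinyl)flavone, whose aryl–CH bond becomes the axis.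

Key step: step 10

Assumption: the target SMILES carries no descriptor for the C6–C8'' axis, so the axis is treated as unspecified and the material is made as the racemate.
Locants: unit 1 has plain and single-primed locants, unit 2 double- and triple-primed ones. In 5 and 6, atoms C2, C3, C4, C4a, C7, C8 and C8a keep their numbers in the flavone, while the lactone atoms C5 and O6 leave as CO2.

Step 1
Reactants: 1 malonyl dichloride (two molecules)
Product: 2 6-chloro-4-hydroxy-2-oxo-2H-pyran-3-carbonyl chloride
Conditions: neat, 35–40 °C, dry N2 sweep, several days; solid washed with dry hexane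
Reagents that add atoms: none
Why: Known self-condensation of malonyl dichloride, in which one molecule C-acylates the enol of a second and the enolised terminal acyl chloride then O-acylates to close the 2-pyranone, with loss of two HCl while C6–Cl and the 3-carbonyl chloride stay in place.

Step 2
Reactants: 2 6-chloro-4-hydroxy-2-oxo-2H-pyran-3-carbonyl chloride; 3 4-methoxyacetophenone
Product: 4 6-chloro-4-hydroxy-3-[3-(4-methoxyphenyl)-3-oxopropanoyl]-2H-pyran-2-one
Conditions: MgBr2·OEt2 (2.5 equiv), iPr2NEt (3 equiv), CH2Cl2, 0 °C to rt; cold 1 M HCl wash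
Reagents that add atoms: none
Why: Claisen-type C-acylation of an aryl methyl ketone under soft enolisation, in which the amine first removes the acidic 4-OH so that the anionic ring shields C6–Cl and the lactone, the acyl chloride carbon is the only strong electrophile left, and the magnesium chelate of the tricarbonyl product prevents a second acylation.

Step 3
Reactants: 4 6-chloro-4-hydroxy-3-[3-(4-methoxyphenyl)-3-oxopropanoyl]-2H-pyran-2-one
Product: 5 7-chloro-2-(4-methoxyphenyl)pyrano[4,3-b]pyran-4,5-dione
Conditions: TsOH·H2O (10 mol %), toluene, reflux, Dean–Stark trap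
Reagents that add atoms: none
Why: Acid-catalysed cyclodehydration of an enolic 1,3-diketone next to a hydroxyl, which is the closing step of the Baker–Venkataraman flavone synthesis and the known way from 3-acetoacetyl-4-hydroxy-2-pyranones to pyrano[4,3-b]pyran-4,5-diones, run with azeotropic water removal so that the hydrolysable C7–Cl is kept.

Step 4
Reactants: 5 7-chloro-2-(4-methoxyphenyl)pyrano[4,3-b]pyran-4,5-dione
Product: 6 7-benzyloxy-2-(4-methoxyphenyl)pyrano[4,3-b]pyran-4,5-dione
Conditions: BnOH (1.0 equiv), iPr2NEt (1.1 equiv), 4 Å MS, CH2Cl2, −20 °C to rt; crystallisation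
Reagents that add atoms: benzyl alcohol, OCc1ccccc1
Why: Addition–elimination at a vinylogous acyl chloride, since C7 is bound to the ring oxygen and is the δ-carbon of the dienone systems ending at C4=O and C5=O, chloride is the best leaving group of the tetrahedral intermediate, and one equivalent of neutral alcohol with a hindered amine (not an alkoxide) avoids opening of the lactone.

Step 5
Reactants: 7 acacetin (5,7-dihydroxy-4'-methoxyflavone)
Product: 8 5,7-bis(benzyloxy)-4'-methoxyflavone
Conditions: BnBr (3 equiv), K2CO3 (4 equiv), DMF, 80 °C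
Reagents that add atoms: benzyl bromide, BrCc1ccccc1
Why: Williamson etherification, in which the free 7-OH reacts first and the hydrogen-bonded 5-OH follows with excess halide and heat in a dipolar aprotic solvent.

Step 6
Reactants: 8 5,7-bis(benzyloxy)-4'-methoxyflavone
Product: 9 5,7-bis(benzyloxy)-8-iodo-4'-methoxyflavone
Conditions: NIS (1.05 equiv), TFA (0.2 equiv), MeCN–CH2Cl2, 0 °C to rt, dark
Reagents that add atoms: N-iodosuccinimide, O=C1CCC(=O)N1I
Why: Electrophilic aromatic iodination, which in 5,7-dialkoxyflavones lacking the 5-OH chelate goes by experience to C8 (ortho to O1 and the 7-alkoxy group, para to the 5-alkoxy group), while C3, the anisyl ring and the benzyl rings are much less nucleophilic.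

Step 7
Reactants: 9 5,7-bis(benzyloxy)-8-iodo-4'-methoxyflavone
Product: 10 5,7-bis(benzyloxy)-4'-methoxyflavone-8-carbaldehyde
Conditions: PdCl2(PPh3)2 (5 mol %), CO (1 atm), HCO2Na (2 equiv), DMF, 100 °C
Reagents that add atoms: carbon monoxide, [C-]#[O+]
Why: Palladium-catalysed reductive carbonylation of an aryl iodide, in which zerovalent palladium inserts into C8–I, CO insertion gives the aroyl complex, and formate delivers hydride by decarboxylation before reductive elimination, under conditions that leave the flavone and the benzyl ethers untouched.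

Step 8
Reactants: 11 chlorodiphenylphosphine; 12 trimethyl orthoformate
Product: 13 (dimethoxymethyl)diphenylphosphine oxide
Conditions: 12 (3 equiv), neat, 0 °C to rt, then 60 °C, gas vented; crystallisation
Reagents that add atoms: none
Why: Michaelis–Arbuzov-type P–C bond formation between a trivalent phosphorus chloride and an orthoformate, ending with loss of chloromethane and formation of the P=O bond.

Step 9
Reactants: 10 5,7-bis(benzyloxy)-4'-methoxyflavone-8-carbaldehyde; 13 (dimethoxymethyl)diphenylphosphine oxide
Product: 15 8-(2,2-dimethoxyvinyl)-5,7-bis(benzyloxy)-4'-methoxyflavone, via hydroxy phosphine oxide adduct 14 (not isolated)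
Conditions: 13, LiN(iPr)2, THF, −100 °C; add 10; then KOtBu, −78 °C to rt; filtration through basic Al2O3, used at once
Reagents that add atoms: none
Why: Horner–Wittig olefination with a lithiated dialkoxymethyl phosphine oxide is the established route from aldehydes to ketene O,O-acetals (methylation of the arylacetic ester enolate would go to carbon), the aldehyde outcompetes the vinylogous-ester C4=O at low temperature, the potassium alkoxide of 14 loses diphenylphosphinate by syn elimination, and no alkene geometry arises because the new terminus bears two methoxy groups.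

Step 10
Reactants: 6 7-benzyloxy-2-(4-methoxyphenyl)pyrano[4,3-b]pyran-4,5-dione; 15 8-(2,2-dimethoxyvinyl)-5,7-bis(benzyloxy)-4'-methoxyflavone
Product: 18 7,5'',7''-tris(benzyloxy)-5,4',4'''-trimethoxy-6,8''-biflavone, via bridged lactone cycloadduct 16 (not isolated), via dimethoxycyclohexadiene 17 (not isolated)
Conditions: 6 (1.5 equiv), 15 (1.0 equiv), powdered 4 Å MS, mesitylene, Ar, base-washed sealed tube, 120 to 150 °C
Reagents that add atoms: none
Why: Proposed new method: the electron-rich ketene acetal adds to the electron-poor fused 2-pyranone in an inverse-electron-demand [4+2] addition (asynchronous concerted, or stepwise through a dimethoxycarbenium/tricarbonyl-enolate zwitterion), its nucleophilic CH carbon (future C6) bonding to C7 and its acetal carbon (future C5) to C4a to give 16. Retro-[4+2] loss of CO2 then gives 17, and 1,2-elimination of methanol, driven by formation of the benzenoid chromone ring, gives 18. The closest known reaction type is the cycloaddition of 3-acyl- and 3-alkoxycarbonyl-2-pyranones with 1,1-dialkoxyalkenes, which gives ortho-alkoxyaryl carbonyl compounds with the same orientation; new here are the pyranone-fused, doubly oxygenated diene and the bulky aryl group on the dienophile. Ring A closes as a six-membered carbocycle by [4+2] addition across the diene termini C4a and C7, and no other ring is formed. No stereocentre survives, since those of 16 and 17 are erased on aromatisation and the C6–C8'' axis forms as the racemate. The step needs attack at C7 and not at C8a or C2: C7 is the δ-terminus of the acceptor system polarised by C4=O and C5=O, only attack there lets the cationic acetal carbon reach C4a in a six-membered array while additions elsewhere are reversible dead ends, and a dimethyl rather than a silyl acetal is chosen so that no silyl transfer can divert the zwitterion.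

Step 11
Reactants: 18 7,5'',7''-tris(benzyloxy)-5,4',4'''-trimethoxy-6,8''-biflavone
Product: 19 5,7,5'',7''-tetrahydroxy-4',4'''-dimethoxy-6,8''-biflavone (CNP0226117.0)
Conditions: BCl3 (12 equiv), C6HMe5 (10 equiv), CH2Cl2, −78 °C to 0 °C; aqueous MeOH quench
Reagents that add atoms: none
Why: Lewis-acid debenzylation with a non-basic cation scavenger is combined with chelation-directed demethylation, because BCl3 held between C4=O and the peri 5-OMe cleaves that ether whereas the two unchelated anisyl ethers are inert to BCl3 at these temperatures.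

Compound list
1 | malonyl dichloride | O=C(Cl)CC(Cl)=O | starting material
2 | 6-chloro-4-hydroxy-2-oxo-2H-pyran-3-carbonyl chloride | O=C(Cl)c1c(O)cc(Cl)oc1=O | intermediate
3 | 4-methoxyacetophenone | CC(=O)c1ccc(OC)cc1 | starting material
4 | 6-chloro-4-hydroxy-3-[3-(4-methoxyphenyl)-3-oxopropanoyl]-2H-pyran-2-one | COc1ccc(cc1)C(=O)CC(=O)c1c(O)cc(Cl)oc1=O | intermediate
5 | 7-chloro-2-(4-methoxyphenyl)pyrano[4,3-b]pyran-4,5-dione | O=c1cc(-c2ccc(OC)cc2)oc2cc(Cl)oc(=O)c12 | intermediate
6 | 7-benzyloxy-2-(4-methoxyphenyl)pyrano[4,3-b]pyran-4,5-dione | O=c1cc(-c2ccc(OC)cc2)oc2cc(OCc3ccccc3)oc(=O)c12 | intermediate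
7 | acacetin | COc1ccc(-c2cc(=O)c3c(O)cc(O)cc3o2)cc1 | starting material
8 | 5,7-bis(benzyloxy)-4'-methoxyflavone | COc1ccc(-c2cc(=O)c3c(OCc4ccccc4)cc(OCc4ccccc4)cc3o2)cc1 | intermediate
9 | 5,7-bis(benzyloxy)-8-iodo-4'-methoxyflavone | COc1ccc(-c2cc(=O)c3c(OCc4ccccc4)cc(OCc4ccccc4)c(I)c3o2)cc1 | intermediate
10 | 5,7-bis(benzyloxy)-4'-methoxyflavone-8-carbaldehyde | COc1ccc(-c2cc(=O)c3c(OCc4ccccc4)cc(OCc4ccccc4)c(C=O)c3o2)cc1 | intermediate
11 | chlorodiphenylphosphine | ClP(c1ccccc1)c1ccccc1 | starting material
12 | trimethyl orthoformate | COC(OC)OC | starting material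
13 | (dimethoxymethyl)diphenylphosphine oxide | COC(OC)P(=O)(c1ccccc1)c1ccccc1 | intermediate
14 | 8-[2-(diphenylphosphoryl)-1-hydroxy-2,2-dimethoxyethyl]-5,7-bis(benzyloxy)-4'-methoxyflavone (racemic, present as its alkoxide, not isolated) | COc1ccc(-c2cc(=O)c3c(OCc4ccccc4)cc(OCc4ccccc4)c(C(O)C(OC)(OC)P(=O)(c4ccccc4)c4ccccc4)c3o2)cc1 | intermediate
15 | 8-(2,2-dimethoxyvinyl)-5,7-bis(benzyloxy)-4'-methoxyflavone | COC(OC)=Cc1c(OCc2ccccc2)cc(OCc2ccccc2)c2c(=O)cc(-c3ccc(OC)cc3)oc12 | intermediate
16 | bridged lactone cycloadduct, a 2-oxabicyclo[2.2.2]octenone with bridgeheads C4a and C7 (racemic, configuration at C6 undefined, not isolated) | O=C1C=C(c2ccc(OC)cc2)OC2=CC3(OCc4ccccc4)OC(=O)C12C(OC)(OC)C3c1c(OCc2ccccc2)cc(OCc2ccccc2)c2c(=O)cc(-c3ccc(OC)cc3)oc12 | intermediate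
17 | 5,5-dimethoxy-5,6-dihydro form of 18 (racemic, not isolated) | O=C1C=C(c2ccc(OC)cc2)OC2=C1C(OC)(OC)C(c1c(OCc3ccccc3)cc(OCc3ccccc3)c3c(=O)cc(-c4ccc(OC)cc4)oc13)C(OCc1ccccc1)=C2 | intermediate
18 | 7,5'',7''-tris(benzyloxy)-5,4',4'''-trimethoxy-6,8''-biflavone | COc1ccc(-c2cc(=O)c3c(OC)c(-c4c(OCc7ccccc7)cc(OCc7ccccc7)c5c(=O)cc(-c6ccc(OC)cc6)oc45)c(OCc7ccccc7)cc3o2)cc1 | intermediate
19 | 5,7,5'',7''-tetrahydroxy-4',4'''-dimethoxy-6,8''-biflavone (CNP0226117.0) | COc1ccc(-c2cc(=O)c3c(O)c(-c4c(O)cc(O)c5c(=O)cc(-c6ccc(OC)cc6)oc45)c(O)cc3o2)cc1 | target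

Total step count: 11.
Longest linear sequence: 6 (steps 5, 6, 7, 9, 10, 11). The diene branch, steps 1–4 followed by 10 and 11, is equally long.

Steps most likely to fail

1. Step 10.
- What may go wrong: the addition may be too slow, because two oxygen donors raise the acceptor level of the diene and the dienophile is hindered.
- Competing processes are thermal electrocyclic opening of the alkoxypyranone, methanolysis of the diene by the liberated methanol, and hydrolysis of the ketene acetal.
- Fallback (known chemistry): the axis is made by cross-coupling instead of ring construction. It sets out from 9 and 7 and returns at 18.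
- Miyaura borylation of 9 (B2pin2, PdCl2(dppf), KOAc, dioxane, 90 °C) should give 5,7-bis(benzyloxy)-4'-methoxyflavone-8-boronic acid pinacol ester F1.
- In parallel, 7 is benzylated at the free 7-OH only (BnBr 1 equiv, K2CO3, acetone) to 7-O-benzylacacetin F2.
- F2 is iodinated at C6 under the influence of the 5-OH (benzyltrimethylammonium dichloroiodate, CaCO3, CH2Cl2–MeOH) to 7-O-benzyl-6-iodoacacetin F3.
- F3 is methylated (MeI, K2CO3, DMF) to 7-benzyloxy-6-iodo-5,4'-dimethoxyflavone F4.
- Suzuki–Miyaura coupling of F1 with F4 (Pd2(dba)3, SPhos, K3PO4, toluene–H2O, 100 °C) should give 18.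

2. Step 4.
- What may go wrong: the alcohol may attack the lactone carbonyl, or a second alcoholysis of the product may occur, so that ring opening takes the place of clean substitution.
- Fallback: acyl activation replaces substitution at C7. It sets out from 5 and returns at 6.
- Brief hydrolysis of 5 (NaHCO3, THF–H2O, 0 °C, then acidification) should stop at the acidic enol 7-hydroxy-2-(4-methoxyphenyl)pyrano[4,3-b]pyran-4,5-dione F5. This is the tautomer of the cyclic anhydride, and its anion resists further attack.
- Benzyl alcohol in warm toluene opens F5 at the non-conjugated carbonyl C7, as with homophthalic anhydride. The product is 2-[2-(benzyloxy)-2-oxoethyl]-6-(4-methoxyphenyl)-4-oxo-4H-pyran-3-carboxylic acid F6.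
- Activation of the acid with (CF3CO)2O in CH2Cl2 lets the ester enol oxygen close the lactone, the way homophthalic monoesters give 3-alkoxyisocoumarins. This returns 6.

3. Step 2.
- What may go wrong: competing O-acylation, attack of the enolate at C6 or at the lactone, or base-induced self-reaction of the acid chloride.
- Fallback: a base-free cycloaddition replaces enolate acylation. It sets out from 2 and 3, returns at 5, and replaces steps 2 and 3.
- Compound 2 is masked with acetone (CH2Cl2, rt) as 7-chloro-2,2-dimethylpyrano[4,3-d][1,3]dioxine-4,5-dione F7.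
- Compound 3 is converted (TMSOTf, Et3N, CH2Cl2, 0 °C) into 1-(4-methoxyphenyl)-1-(trimethylsilyloxy)ethene F8.
- Heating F7 in toluene releases acetone and the acylketene 6-chloro-3-(oxomethylidene)pyran-2,4-dione F9.
- F8 traps F9 by hetero-Diels–Alder addition as 7-chloro-2-(4-methoxyphenyl)-2-(trimethylsilyloxy)-2,3-dihydropyrano[4,3-b]pyran-4,5-dione F10.
- Acid work-up removes the silanol from F10 and gives 5.

Further compounds
F1 | step 10 | 5,7-bis(benzyloxy)-4'-methoxyflavone-8-boronic acid pinacol ester | COc1ccc(-c2cc(=O)c3c(OCc4ccccc4)cc(OCc4ccccc4)c(B4OC(C)(C)C(C)(C)O4)c3o2)cc1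
F2 | step 10 | 7-O-benzylacacetin | COc1ccc(-c2cc(=O)c3c(O)cc(OCc4ccccc4)cc3o2)cc1
F3 | step 10 | 7-O-benzyl-6-iodoacacetin | COc1ccc(-c2cc(=O)c3c(O)c(I)c(OCc4ccccc4)cc3o2)cc1
F4 | step 10 | 7-benzyloxy-6-iodo-5,4'-dimethoxyflavone | COc1ccc(-c2cc(=O)c3c(OC)c(I)c(OCc4ccccc4)cc3o2)cc1
F5 | step 4 | 7-hydroxy-2-(4-methoxyphenyl)pyrano[4,3-b]pyran-4,5-dione | O=c1cc(-c2ccc(OC)cc2)oc2cc(O)oc(=O)c12
F6 | step 4 | 2-[2-(benzyloxy)-2-oxoethyl]-6-(4-methoxyphenyl)-4-oxo-4H-pyran-3-carboxylic acid | COc1ccc(cc1)-c1cc(=O)c(C(=O)O)c(CC(=O)OCc2ccccc2)o1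
F7 | step 2 | 7-chloro-2,2-dimethylpyrano[4,3-d][1,3]dioxine-4,5-dione | CC1(C)Oc2cc(Cl)oc(=O)c2C(=O)O1
F8 | step 2 | 1-(4-methoxyphenyl)-1-(trimethylsilyloxy)ethene | COc1ccc(cc1)C(=C)O[Si](C)(C)C
F9 | step 2 | 6-chloro-3-(oxomethylidene)pyran-2,4-dione | O=C=C1C(=O)C=C(Cl)OC1=O
F10 | step 2 | 7-chloro-2-(4-methoxyphenyl)-2-(trimethylsilyloxy)-2,3-dihydropyrano[4,3-b]pyran-4,5-dione (racemic) | O=C1CC(O[Si](C)(C)C)(c2ccc(OC)cc2)Oc2cc(Cl)oc(=O)c12
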